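**Retrosynthetic overview**
1. Target 26 ⇐ O-acetylation and ester-to-carbinol conversion ⇐ epoxy alcohol 24 ⇐ hydroxyl-directed epoxidation of cycloheptenol 23 (the two oxirane C–O bonds, and C2/C3, are set from the C1 hydroxyl).
2. 23 ⇐ ring-closing metathesis of diene 22 (C2=C3); the C1 carbinol ⇐ ligand-controlled alkenylzinc addition to α-quaternary aldehyde 18.
3. 18 ⇐ dithiane unmasking and vinylogous HWE on methyl ketone 14; 14 ⇐ conjugate addition of a homoallyl copper reagent to acylcyclopentene 10 (sets C6, C7).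
4. 10 ⇐ Stille acylation of enol triflate 7 ⇐ new catalytic asymmetric conjugate methylation/O-triflation of dithianyl enone 5 (sets C10) ⇐ 3-ethoxycyclopentenone 1 + 1,3-dithiane 2.
5. Ring order: the five-membered ring is bought in 1, the seven-membered ring is closed by metathesis, the oxirane is formed last.

Assumption: skeleton numbering used in the text (not IUPAC) is C1 = acetoxy carbon, C2/C3 = oxirane carbons (C3 bears Me), C4/C5 = CH2, C6 = ring-fusion CH, C7 = side-chain-bearing CH, C8/C9 = CH2, C10 = quaternary ring-fusion carbon; the listed starting materials are taken as commercial.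

**Step 1**
Reactants: 1 3-ethoxycyclopent-2-en-1-one; 2 1,3-dithiane
Product: 5 3-(1,3-dithian-2-yl)cyclopent-2-en-1-one, via 2-lithio-1,3-dithiane 3 (not isolated), via lithium carbinolate 4 (not isolated)
Conditions: 2, n-BuLi, THF, −30 °C; then 1, −78 → 0 °C; then 2 M aq. HCl, rt
Reagents that add atoms: 1,3-dithiane 2 (C1CSCSC1); water (O)
Why: Corey–Seebach dithiane anion adds 1,2 to the vinylogous ester and the acid work-up effects the Stork–Danheiser hydrolysis–dehydration, transposing the carbonyl to give the 3-substituted enone; no stereocentre is formed.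

**Step 2**
Reactants: 5 3-(1,3-dithian-2-yl)cyclopent-2-en-1-one
Product: 7 (3S)-3-(1,3-dithian-2-yl)-3-methylcyclopent-1-en-1-yl trifluoromethanesulfonate, via aluminium enolate 6 (not isolated)
Conditions: Me3Al (1.5 equiv), Cu(OTf)2 (5 mol%), chiral sulfonate-bearing imidazolinium NHC precursor (6 mol%, pre-mixed with Ag2O, 3 mol%), Et2O, −30 °C; then Tf2O (2 equiv), −78 → 0 °C
Reagents that add atoms: trimethylaluminium (C[Al](C)C); trifluoromethanesulfonic anhydride (O=S(=O)(OS(=O)(=O)C(F)(F)F)C(F)(F)F)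
Why: Proposed new method: enantioselective conjugate methylation of a β-(1,3-dithian-2-yl)cyclopentenone by Me3Al under chiral NHC–copper catalysis with one-flask O-triflation of the aluminium enolate; Me3Al both activates the enone carbonyl and transmetalates methyl to the NHC–copper centre, whose methyl adds to the β-carbon on the enone face left open by the sulfonate-bridged NHC–Cu–Al assembly (ligand enantiomer chosen for 3S, which sets C10), the hard aluminium preferring the carbonyl oxygen and the strongly bound NHC keeping the soft thioacetal sulfurs from sequestering copper, and the regiodefined dimethylaluminium enolate 6 is then sulfonylated on oxygen by Tf2O; closest known reaction type: NHC– or phosphoramidite–copper-catalysed asymmetric conjugate addition of trialkylaluminium reagents to 3-alkylcycloalkenones forming all-carbon quaternary centres, with capture of the aluminium enolate by acylating or silylating agents.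

**Step 3**
Reactants: 7 (3S)-3-(1,3-dithian-2-yl)-3-methylcyclopent-1-en-1-yl trifluoromethanesulfonate; 8 tributyl(1-ethoxyethenyl)stannane
Product: 10 1-[(3S)-3-(1,3-dithian-2-yl)-3-methylcyclopent-1-en-1-yl]ethan-1-one, via ethoxydiene 9 (not isolated)
Conditions: 8, Pd(PPh3)4 (5 mol%), LiCl (3 equiv), THF, 65 °C; then 1 M aq. HCl, rt
Reagents that add atoms: tributyl(1-ethoxyethenyl)stannane 8 (CCOC(=C)[Sn](CCCC)(CCCC)CCCC); water (O)
Why: Stille coupling of the enol triflate (LiCl-assisted transmetalation) with the 1-ethoxyvinyl stannane, then acid hydrolysis of the enol ether, gives the methyl ketone conjugated to the C6=C7 alkene; C10 is untouched.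

**Step 4**
Reactants: 10 1-[(3S)-3-(1,3-dithian-2-yl)-3-methylcyclopent-1-en-1-yl]ethan-1-one; 11 4-bromo-2-methylbut-1-ene
Product: 14 1-[(1R,2S,3S)-3-(1,3-dithian-2-yl)-3-methyl-2-(3-methylbut-3-en-1-yl)cyclopentyl]ethan-1-one, via Grignard reagent 12 (not isolated), via silyl enol ether 13 (not isolated)
Conditions: 11, Mg, THF; then CuBr·SMe2 (10 mol%), TMSCl, 10, THF, −78 → −30 °C; 1 M aq. HCl; then K2CO3, MeOH, rt
Reagents that add atoms: 4-bromo-2-methylbut-1-ene 11 (C=C(C)CCBr)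
Why: Copper-catalysed, TMSCl-accelerated conjugate addition of the homoallyl Grignard reagent: the nucleophile attacks C6 anti to the bulky dithianyl group on the neighbouring quaternary C10 (sets 6S, chain trans to C1), and base equilibration of the enolisable C7 puts the acetyl group trans to the new chain (7R).

**Step 5**
Reactants: 14 1-[(1R,2S,3S)-3-(1,3-dithian-2-yl)-3-methyl-2-(3-methylbut-3-en-1-yl)cyclopentyl]ethan-1-one; 15 triethyl 4-phosphonocrotonate
Product: 17 ethyl (2E,4E)-5-[(1R,2S,3S)-3-(1,3-dithian-2-yl)-3-methyl-2-(3-methylbut-3-en-1-yl)cyclopentyl]hexa-2,4-dienoate, via lithiated phosphonate 16 (not isolated)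
Conditions: 15, LiN(SiMe3)2, THF, −78 °C; then 14, −78 → 40 °C
Reagents that add atoms: triethyl 4-phosphonocrotonate 15 (CCOC(=O)/C=C/CP(=O)(OCC)OCC)
Why: Vinylogous Horner–Wadsworth–Emmons olefination of the methyl ketone; the 2E alkene comes from the reagent and the new trisubstituted alkene forms E because the branched C7 substituent avoids the cis position next to the dienoate chain (allylic strain in the Z isomer).

**Step 6**
Reactants: 17 ethyl (2E,4E)-5-[(1R,2S,3S)-3-(1,3-dithian-2-yl)-3-methyl-2-(3-methylbut-3-en-1-yl)cyclopentyl]hexa-2,4-dienoate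
Product: 18 ethyl (2E,4E)-5-[(1R,2S,3S)-3-formyl-3-methyl-2-(3-methylbut-3-en-1-yl)cyclopentyl]hexa-2,4-dienoate
Conditions: MeI (10 equiv), CaCO3, MeCN–H2O (4:1), 45 °C
Reagents that add atoms: water (O)
Why: Alkylative dithiane hydrolysis (S-methylation, then water attack on the thionium ion) unmasks the neopentyl aldehyde without touching alkenes or ester; C10 is quaternary and cannot epimerise.

**Step 7**
Reactants: 18 ethyl (2E,4E)-5-[(1R,2S,3S)-3-formyl-3-methyl-2-(3-methylbut-3-en-1-yl)cyclopentyl]hexa-2,4-dienoate; 19 hex-1-yne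
Product: 22 ethyl (2E,4E)-5-[(1R,2S,3S)-3-[(1R,2E)-1-hydroxyhept-2-en-1-yl]-3-methyl-2-(3-methylbut-3-en-1-yl)cyclopentyl]hexa-2,4-dienoate, via alkenylborane 20 (not isolated), via alkenylzinc reagent 21 (not isolated)
Conditions: 19, Cy2BH (from BH3·SMe2 + cyclohexene), hexane, 0 °C → rt; Et2Zn, −78 °C; (2R)-(+)-3-exo-morpholinoisoborneol (MIB, 5 mol%), 18, toluene, −10 °C; aq. NH4Cl
Reagents that add atoms: hex-1-yne 19 (C#CCCCC)
Why: Oppolzer-type catalytic asymmetric alkenylzinc addition (alkyne hydroboration, boron-to-zinc exchange, amino-alcohol-accelerated addition): the (2R)-MIB–zinc complex delivers the (E)-hexenyl group to one aldehyde face under ligand control, the uncatalysed background on this α-quaternary aldehyde being negligible, which sets C1 as R; the ester is inert to organozinc reagents.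

**Step 8**
Reactants: 22 ethyl (2E,4E)-5-[(1R,2S,3S)-3-[(1R,2E)-1-hydroxyhept-2-en-1-yl]-3-methyl-2-(3-methylbut-3-en-1-yl)cyclopentyl]hexa-2,4-dienoate
Product: 23 ethyl (2E,4E)-5-[(1R,3aS,4R,8aS)-4-hydroxy-3a,6-dimethyl-1,2,3,3a,4,7,8,8a-octahydroazulen-1-yl]hexa-2,4-dienoate
Conditions: second-generation Grubbs catalyst (H2IMes)(PCy3)Cl2Ru=CHPh (10 mol%), toluene (5 mM), 80 °C
Reagents that add atoms: none
Why: Ring-closing olefin metathesis between the allylic-alcohol alkene and the 1,1-disubstituted alkene, which sit on trans-disposed arms of the cyclopentane, closes the trans-fused seven-membered ring with the trisubstituted C2=C3 alkene and expels hex-1-ene; no stereocentre changes.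

**Step 9**
Reactants: 23 ethyl (2E,4E)-5-[(1R,3aS,4R,8aS)-4-hydroxy-3a,6-dimethyl-1,2,3,3a,4,7,8,8a-octahydroazulen-1-yl]hexa-2,4-dienoate
Product: 24 ethyl (2E,4E)-5-[(1R,3aS,4S,5S,6R,8aS)-5,6-epoxy-4-hydroxy-3a,6-dimethyldecahydroazulen-1-yl]hexa-2,4-dienoate
Conditions: VO(acac)2 (5 mol%), t-BuOOH (1.5 equiv, in decane), CH2Cl2, 0 °C → rt
Reagents that add atoms: tert-butyl hydroperoxide (CC(C)(C)OO)
Why: Hydroxyl-directed vanadium-catalysed epoxidation (Sharpless–Michaelson type): the peroxide oxygen is transferred within the vanadate ester of the C1 alkoxide, so the C2–O and C3–O bonds form on the face syn to the hydroxyl (2S,3R in skeleton numbering), while the electron-poor dienoate is not touched.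

**Step 10**
Reactants: 24 ethyl (2E,4E)-5-[(1R,3aS,4S,5S,6R,8aS)-5,6-epoxy-4-hydroxy-3a,6-dimethyldecahydroazulen-1-yl]hexa-2,4-dienoate
Product: 25 (3E,5E)-6-[(1R,3aS,4S,5S,6R,8aS)-5,6-epoxy-4-hydroxy-3a,6-dimethyldecahydroazulen-1-yl]-2-methylhepta-3,5-dien-2-ol
Conditions: MeLi (4 equiv), THF, −78 → 0 °C; aq. NH4Cl
Reagents that add atoms: methyllithium ([Li]C)
Why: Double 1,2-addition of methyllithium to the ester (after deprotonation of the C1 hydroxyl) gives the tertiary carbinol; the trisubstituted epoxide and the cis alkoxide (no Payne pathway) are unaffected at low temperature.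

**Step 11**
Reactants: 25 (3E,5E)-6-[(1R,3aS,4S,5S,6R,8aS)-5,6-epoxy-4-hydroxy-3a,6-dimethyldecahydroazulen-1-yl]-2-methylhepta-3,5-dien-2-ol
Product: 26 (1R,3aS,4S,5S,6R,8aS)-5,6-epoxy-1-[(2E,4E)-6-hydroxy-6-methylhepta-2,4-dien-2-yl]-3a,6-dimethyldecahydroazulen-4-yl acetate
Conditions: Ac2O, pyridine, DMAP (10 mol%), CH2Cl2, 0 °C → rt
Reagents that add atoms: acetic anhydride (CC(=O)OC(C)=O)
Why: DMAP-catalysed acyl transfer acetylates the secondary C1 hydroxyl while the hindered tertiary allylic hydroxyl of the side chain does not react at room temperature; no stereocentre changes.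

**Compound list**
1 | 3-ethoxycyclopent-2-en-1-one | CCOC1=CC(=O)CC1 | starting material
2 | 1,3-dithiane | C1CSCSC1 | starting material
3 | 2-lithio-1,3-dithiane | [Li]C1SCCCS1 | intermediate
4 | lithium 1-(1,3-dithian-2-yl)-3-ethoxycyclopent-2-en-1-olate (racemic) | CCOC1=CC(O[Li])(C2SCCCS2)CC1 | intermediate
5 | 3-(1,3-dithian-2-yl)cyclopent-2-en-1-one | O=C1CCC(C2SCCCS2)=C1 | intermediate
6 | dimethylaluminium (3S)-3-(1,3-dithian-2-yl)-3-methylcyclopent-1-en-1-olate | C[Al](C)OC1=C[C@@](C)(C2SCCCS2)CC1 | intermediate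
7 | (3S)-3-(1,3-dithian-2-yl)-3-methylcyclopent-1-en-1-yl trifluoromethanesulfonate | FC(F)(F)S(=O)(=O)OC1=C[C@@](C)(C2SCCCS2)CC1 | intermediate
8 | tributyl(1-ethoxyethenyl)stannane | CCOC(=C)[Sn](CCCC)(CCCC)CCCC | starting material
9 | 2-[(1S)-3-(1-ethoxyethenyl)-1-methylcyclopent-2-en-1-yl]-1,3-dithiane | CCOC(=C)C1=C[C@@](C)(C2SCCCS2)CC1 | intermediate
10 | 1-[(3S)-3-(1,3-dithian-2-yl)-3-methylcyclopent-1-en-1-yl]ethan-1-one | CC(=O)C1=C[C@@](C)(C2SCCCS2)CC1 | intermediate
11 | 4-bromo-2-methylbut-1-ene | C=C(C)CCBr | starting material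
12 | (3-methylbut-3-en-1-yl)magnesium bromide | C=C(C)CC[Mg]Br | intermediate
13 | 2-[(1S,2S)-1-methyl-2-(3-methylbut-3-en-1-yl)-3-{1-[(trimethylsilyl)oxy]ethylidene}cyclopentyl]-1,3-dithiane | C1(SCCCS1)[C@@]2(C)CCC(=C(C)O[Si](C)(C)C)[C@@H]2CCC(C)=C | intermediate
14 | 1-[(1R,2S,3S)-3-(1,3-dithian-2-yl)-3-methyl-2-(3-methylbut-3-en-1-yl)cyclopentyl]ethan-1-one | C1(SCCCS1)[C@@]2(C)CC[C@@H](C(C)=O)[C@@H]2CCC(C)=C | intermediate
15 | triethyl 4-phosphonocrotonate, ethyl (2E)-4-(diethoxyphosphoryl)but-2-enoate | CCOC(=O)/C=C/CP(=O)(OCC)OCC | starting material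
16 | ethyl (2E)-4-(diethoxyphosphoryl)-4-lithiobut-2-enoate | CCOC(=O)/C=C/C([Li])P(=O)(OCC)OCC | intermediate
17 | ethyl (2E,4E)-5-[(1R,2S,3S)-3-(1,3-dithian-2-yl)-3-methyl-2-(3-methylbut-3-en-1-yl)cyclopentyl]hexa-2,4-dienoate | C1(SCCCS1)[C@@]2(C)CC[C@@H](/C(C)=C/C=C/C(=O)OCC)[C@@H]2CCC(C)=C | intermediate
18 | ethyl (2E,4E)-5-[(1R,2S,3S)-3-formyl-3-methyl-2-(3-methylbut-3-en-1-yl)cyclopentyl]hexa-2,4-dienoate | O=C[C@@]1(C)CC[C@@H](/C(C)=C/C=C/C(=O)OCC)[C@@H]1CCC(C)=C | intermediate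
19 | hex-1-yne | C#CCCCC | starting material
20 | dicyclohexyl[(1E)-hex-1-en-1-yl]borane | CCCC/C=C/B(C1CCCCC1)C1CCCCC1 | intermediate
21 | ethyl[(1E)-hex-1-en-1-yl]zinc | CCCC/C=C/[Zn]CC | intermediate
22 | ethyl (2E,4E)-5-[(1R,2S,3S)-3-[(1R,2E)-1-hydroxyhept-2-en-1-yl]-3-methyl-2-(3-methylbut-3-en-1-yl)cyclopentyl]hexa-2,4-dienoate | O[C@H](/C=C/CCCC)[C@@]1(C)CC[C@@H](/C(C)=C/C=C/C(=O)OCC)[C@@H]1CCC(C)=C | intermediate
23 | ethyl (2E,4E)-5-[(1R,3aS,4R,8aS)-4-hydroxy-3a,6-dimethyl-1,2,3,3a,4,7,8,8a-octahydroazulen-1-yl]hexa-2,4-dienoate | O[C@@H]1C=C(C)CC[C@H]2[C@H](/C(C)=C/C=C/C(=O)OCC)CC[C@]12C | intermediate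
24 | ethyl (2E,4E)-5-[(1R,3aS,4S,5S,6R,8aS)-5,6-epoxy-4-hydroxy-3a,6-dimethyldecahydroazulen-1-yl]hexa-2,4-dienoate | O[C@@H]1[C@@H]2O[C@]2(C)CC[C@H]2[C@H](/C(C)=C/C=C/C(=O)OCC)CC[C@]12C | intermediate
25 | (3E,5E)-6-[(1R,3aS,4S,5S,6R,8aS)-5,6-epoxy-4-hydroxy-3a,6-dimethyldecahydroazulen-1-yl]-2-methylhepta-3,5-dien-2-ol | O[C@@H]1[C@@H]2O[C@]2(C)CC[C@H]2[C@H](/C(C)=C/C=C/C(C)(C)O)CC[C@]12C | intermediate
26 | (1R,3aS,4S,5S,6R,8aS)-5,6-epoxy-1-[(2E,4E)-6-hydroxy-6-methylhepta-2,4-dien-2-yl]-3a,6-dimethyldecahydroazulen-4-yl acetate (CNP0265175.2) | CC(=O)O[C@@H]1[C@@H]2O[C@]2(C)CC[C@H]2[C@H](/C(C)=C/C=C/C(C)(C)O)CC[C@]12C | target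

**Step count**
Total step count: 11. Longest linear sequence: 11 steps (1 → 26).

**Three steps most likely to fail, with fallbacks**

Step 2 (the proposed new reaction). The branched, sulfur-bearing β-substituent may slow the conjugate addition or lower the selectivity, and the one-flask triflation of the aluminium enolate is untested. The fallback uses the established NHC–copper conjugate addition of an α-silylvinyl aluminium reagent to a 3-methyl enone; it sets out from 1 and comes back to the route at 10. MeLi addition to 1 and acid hydrolysis give 3-methylcyclopent-2-en-1-one F1. Conjugate addition of the alane made from ethynyltrimethylsilane and iBu2AlH (Cu(OTf)2, chiral NHC), with TMSOTf capture of the enolate, gives the silyl enol ether trimethyl({(3S)-3-methyl-3-[1-(trimethylsilyl)ethenyl]cyclopent-1-en-1-yl}oxy)silane F2. MeLi followed by Comins' reagent converts it into the triflate (3S)-3-methyl-3-[1-(trimethylsilyl)ethenyl]cyclopent-1-en-1-yl trifluoromethanesulfonate F3. Stille coupling with 8 under the step 3 conditions gives the ethoxydiene {1-[(1S)-3-(1-ethoxyethenyl)-1-methylcyclopent-2-en-1-yl]ethenyl}trimethylsilane F4 and, after aqueous HCl, the enone 1-{(3S)-3-methyl-3-[1-(trimethylsilyl)ethenyl]cyclopent-1-en-1-yl}ethan-1-one F5. CF3CO2H removes the silyl group to give 1-[(3R)-3-ethenyl-3-methylcyclopent-1-en-1-yl]ethan-1-one F6 (the descriptor changes only because the CIP priorities change). Ozonolysis of the vinyl group (O3, CH2Cl2, −78 °C, then Me2S; the acetyl-conjugated ring alkene reacts more slowly) gives (1S)-3-acetyl-1-methylcyclopent-2-ene-1-carbaldehyde F7. Propane-1,3-dithiol with BF3·OEt2 converts the aldehyde, not the conjugated ketone, into the dithiane 10.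

Step 5. A hindered methyl ketone may enolise instead of adding the vinylogous phosphonate, and the new trisubstituted alkene may form as an E/Z mixture. The fallback builds that alkene by carbometalation and cross-coupling instead of olefination; it sets out from 14 and comes back at 17. LiN(iPr)2 and ClP(O)(OEt)2 give the enol phosphate diethyl 1-[(1R,2S,3S)-3-(1,3-dithian-2-yl)-3-methyl-2-(3-methylbut-3-en-1-yl)cyclopentyl]ethenyl phosphate F8. Excess LiN(iPr)2 eliminates it to the alkyne 2-[(1S,2S,3R)-3-ethynyl-1-methyl-2-(3-methylbut-3-en-1-yl)cyclopentyl]-1,3-dithiane F9. Cp2ZrCl2-catalysed syn-carboalumination with Me3Al gives the alkenylalane {(1E)-2-[(1R,2S,3S)-3-(1,3-dithian-2-yl)-3-methyl-2-(3-methylbut-3-en-1-yl)cyclopentyl]prop-1-en-1-yl}dimethylalumane F10. I2 converts it into the vinyl iodide 2-[(1S,2S,3R)-3-[(1E)-1-iodoprop-1-en-2-yl]-1-methyl-2-(3-methylbut-3-en-1-yl)cyclopentyl]-1,3-dithiane F11. Heck coupling of F11 with ethyl acrylate (Pd(OAc)2, Ag2CO3, DMF, 50 °C) gives 17 with both alkenes E.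

Step 7. The aldehyde is very hindered, and the ligand must override the intrinsic facial preference of the substrate, which is predicted to favour the other C1 epimer for carbon nucleophiles. The fallback sets C1 by catalyst-controlled ketone reduction instead; it sets out from 18 and comes back at 23. CH2=CHMgBr (THF, −78 °C) adds to the aldehyde to give ethyl (2E,4E)-5-[(1R,2S,3S)-3-(1-hydroxyprop-2-en-1-yl)-3-methyl-2-(3-methylbut-3-en-1-yl)cyclopentyl]hexa-2,4-dienoate F12 as a mixture of C1 epimers. Dess–Martin periodinane oxidises both epimers to the vinyl ketone ethyl (2E,4E)-5-[(1R,2S,3S)-3-methyl-2-(3-methylbut-3-en-1-yl)-3-(prop-2-enoyl)cyclopentyl]hexa-2,4-dienoate F13. Catecholborane with (S)-2-methyl-CBS-oxazaborolidine (quaternary carbon as the large, vinyl as the small substituent; this is also the Felkin-preferred sense for hydride) gives the carbinol ethyl (2E,4E)-5-[(1R,2S,3S)-3-[(1R)-1-hydroxyprop-2-en-1-yl]-3-methyl-2-(3-methylbut-3-en-1-yl)cyclopentyl]hexa-2,4-dienoate F14. Ring-closing metathesis of F14 under the step 8 conditions, now with a terminal vinyl group and loss of ethene, gives 23.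

**Further compounds**
F1 | step 2 | 3-methylcyclopent-2-en-1-one | CC1=CC(=O)CC1
F2 | step 2 | trimethyl({(3S)-3-methyl-3-[1-(trimethylsilyl)ethenyl]cyclopent-1-en-1-yl}oxy)silane | C[Si](C)(C)OC1=C[C@@](C)(C(=C)[Si](C)(C)C)CC1
F3 | step 2 | (3S)-3-methyl-3-[1-(trimethylsilyl)ethenyl]cyclopent-1-en-1-yl trifluoromethanesulfonate | FC(F)(F)S(=O)(=O)OC1=C[C@@](C)(C(=C)[Si](C)(C)C)CC1
F4 | step 2 | {1-[(1S)-3-(1-ethoxyethenyl)-1-methylcyclopent-2-en-1-yl]ethenyl}trimethylsilane | CCOC(=C)C1=C[C@@](C)(C(=C)[Si](C)(C)C)CC1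
F5 | step 2 | 1-{(3S)-3-methyl-3-[1-(trimethylsilyl)ethenyl]cyclopent-1-en-1-yl}ethan-1-one | CC(=O)C1=C[C@@](C)(C(=C)[Si](C)(C)C)CC1
F6 | step 2 | 1-[(3R)-3-ethenyl-3-methylcyclopent-1-en-1-yl]ethan-1-one | CC(=O)C1=C[C@@](C)(C=C)CC1
F7 | step 2 | (1S)-3-acetyl-1-methylcyclopent-2-ene-1-carbaldehyde | CC(=O)C1=C[C@@](C)(C=O)CC1
F8 | step 5 | diethyl 1-[(1R,2S,3S)-3-(1,3-dithian-2-yl)-3-methyl-2-(3-methylbut-3-en-1-yl)cyclopentyl]ethenyl phosphate | C1(SCCCS1)[C@@]2(C)CC[C@@H](C(=C)OP(=O)(OCC)OCC)[C@@H]2CCC(C)=C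
F9 | step 5 | 2-[(1S,2S,3R)-3-ethynyl-1-methyl-2-(3-methylbut-3-en-1-yl)cyclopentyl]-1,3-dithiane | C1(SCCCS1)[C@@]2(C)CC[C@@H](C#C)[C@@H]2CCC(C)=C
F10 | step 5 | {(1E)-2-[(1R,2S,3S)-3-(1,3-dithian-2-yl)-3-methyl-2-(3-methylbut-3-en-1-yl)cyclopentyl]prop-1-en-1-yl}dimethylalumane | C1(SCCCS1)[C@@]2(C)CC[C@@H](/C(C)=C/[Al](C)C)[C@@H]2CCC(C)=C
F11 | step 5 | 2-[(1S,2S,3R)-3-[(1E)-1-iodoprop-1-en-2-yl]-1-methyl-2-(3-methylbut-3-en-1-yl)cyclopentyl]-1,3-dithiane | C1(SCCCS1)[C@@]2(C)CC[C@@H](/C(C)=C/I)[C@@H]2CCC(C)=C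
F12 | step 7 | ethyl (2E,4E)-5-[(1R,2S,3S)-3-(1-hydroxyprop-2-en-1-yl)-3-methyl-2-(3-methylbut-3-en-1-yl)cyclopentyl]hexa-2,4-dienoate (both carbinol epimers) | OC(C=C)[C@@]1(C)CC[C@@H](/C(C)=C/C=C/C(=O)OCC)[C@@H]1CCC(C)=C
F13 | step 7 | ethyl (2E,4E)-5-[(1R,2S,3S)-3-methyl-2-(3-methylbut-3-en-1-yl)-3-(prop-2-enoyl)cyclopentyl]hexa-2,4-dienoate | C=CC(=O)[C@@]1(C)CC[C@@H](/C(C)=C/C=C/C(=O)OCC)[C@@H]1CCC(C)=C
F14 | step 7 | ethyl (2E,4E)-5-[(1R,2S,3S)-3-[(1R)-1-hydroxyprop-2-en-1-yl]-3-methyl-2-(3-methylbut-3-en-1-yl)cyclopentyl]hexa-2,4-dienoate | O[C@H](C=C)[C@@]1(C)CC[C@@H](/C(C)=C/C=C/C(=O)OCC)[C@@H]1CCC(C)=C
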